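Ring D is made last, from an α-diazo enone that joins the two benzyl-protected chroman units and from methoxyacetylene. Ring D is a 3-methoxyphenol whose d1 (bearing chroman C4) is flanked by d2–OMe and by d6 (bearing C3''), with d4–OH para to d1; this is the native output of a vinylketene–alkoxyalkyne benzannulation. One photochemical operation (Wolff shift, [2+2], 4π opening, 6π closure) forms d1–d6, d1–d2, d3–d4 and d4–d5 and leaves the phenol free. In the precursor the diazo carbon sits on C4 of a trans-3-aryl chroman and the α-carbon of the vinyl ketone on C3'' of the second chroman; all three stereocentres are in place beforehand.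

Key step: step 14

Assumption: the sense of asymmetric induction in step 5 is assigned by analogy with the accepted model for this catalyst family; if the catalyst delivered the mirror image, its enantiomeric ligand would be used. In step 9 the catalyst enantiomer that leads to (S)-13 is identified by a test reaction.

Labels: C2–C8a belong to the 3-aryl chroman, C2''–C8a'' to the second chroman, d1–d6 to ring D (d1 on C4, d2 OMe, d4 OH, d6 on C3''). Unit A = 7-(benzyloxy)-3-[3-(benzyloxy)-2,4-dimethoxyphenyl]chroman-4-yl, (3R) with C4 trans to the aryl group as in the target. Unit B = 7-(benzyloxy)chroman-3-yl with the C3'' geometry of the target. The descriptor at C3'' switches between (S) and (R) along the route only because the CIP priority of the side chain changes.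

Step 1
Reactants: 1 2,6-dimethoxyphenol
Product: 2 2-(benzyloxy)-1,3-dimethoxybenzene
Conditions: BnBr (1.1 equiv), K2CO3, DMF, 25–50 °C
Reagents that add atoms: benzyl bromide BrCc1ccccc1
Why: Williamson ether synthesis on the phenoxide (SN2 at benzyl bromide) should mask the ring B hydroxyl as the benzyl ether that is removed only in the last step.

Step 2
Reactants: 2 2-(benzyloxy)-1,3-dimethoxybenzene
Product: 3 2-(benzyloxy)-4-bromo-1,3-dimethoxybenzene
Conditions: NBS (1.0 equiv), MeCN, 0 → 25 °C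
Reagents that add atoms: N-bromosuccinimide O=C1CCC(=O)N1Br
Why: Electrophilic aromatic bromination should go to C4, ortho to one methoxy group and para to the other, because the central benzyloxy group is twisted out of conjugation, as is usual for 1,2,3-trialkoxybenzenes.

Step 3
Reactants: 4 7-hydroxychroman-4-one
Product: 5 7-(benzyloxy)chroman-4-one
Conditions: BnBr (1.1 equiv), K2CO3, acetone, reflux
Reagents that add atoms: benzyl bromide BrCc1ccccc1
Why: Williamson ether synthesis under mild carbonate conditions, which the chromanone should tolerate without retro-oxa-Michael ring opening.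

Step 4
Reactants: 5 7-(benzyloxy)chroman-4-one; 3 2-(benzyloxy)-4-bromo-1,3-dimethoxybenzene
Product: 6 rac-7-(benzyloxy)-3-[3-(benzyloxy)-2,4-dimethoxyphenyl]chroman-4-one
Conditions: Pd(OAc)2 (3 mol %), XPhos (6 mol %), K3PO4 (2.3 equiv), toluene, 90 °C
Reagents that add atoms: none
Why: Palladium-catalysed α-arylation of a ketone enolate (Buchwald–Hartwig type), known for chroman-4-ones as a direct route to isoflavanones, should join ring B to C3, which is left racemic on purpose because it is resolved dynamically in step 5.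

Step 5
Reactants: 6 rac-7-(benzyloxy)-3-[3-(benzyloxy)-2,4-dimethoxyphenyl]chroman-4-one
Product: 7 (3R,4R)-7-(benzyloxy)-3-[3-(benzyloxy)-2,4-dimethoxyphenyl]chroman-4-ol (3,4-cis)
Conditions: RuCl(p-cymene)[(R,R)-TsDPEN] (2 mol %), HCO2H/Et3N (5:2), EtOAc, 40 °C
Reagents that add atoms: none
Why: Noyori-type asymmetric transfer hydrogenation with dynamic kinetic resolution: the isoflavanone racemises through its enol in the Et3N-containing medium while the (R,R)-catalyst reduces the (3R)-ketone preferentially with hydride delivery anti to the aryl group, so the catalyst sets both C3 (R) and C4 (R, cis).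

Step 6
Reactants: 7 (3R,4R)-7-(benzyloxy)-3-[3-(benzyloxy)-2,4-dimethoxyphenyl]chroman-4-ol
Product: 8 methyl 2-{(3R,4S)-7-(benzyloxy)-3-[3-(benzyloxy)-2,4-dimethoxyphenyl]chroman-4-yl}acetate (3,4-trans)
Conditions: CH2=C(OMe)OSiMe2tBu (2.5 equiv), Me3SiOTf (0.2 equiv), CH2Cl2, −78 → −40 °C
Reagents that add atoms: 1-(tert-butyldimethylsilyloxy)-1-methoxyethene C=C(OC)O[Si](C)(C)C(C)(C)C
Why: Lewis-acid-mediated SN1 substitution of a benzylic alcohol by a silyl ketene acetal (Mukaiyama-type alkylation): the C4 cation, stabilised by O1 and the C7 ether, is planar and should be attacked on the face opposite the C3 aryl group, which sets C4 (S) trans to the intact C3 centre, as in C4 substitutions of flavan-3-ol derivatives.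

Step 7
Reactants: 8 methyl 2-{(3R,4S)-7-(benzyloxy)-3-[3-(benzyloxy)-2,4-dimethoxyphenyl]chroman-4-yl}acetate
Product: 9 2-{(3R,4S)-7-(benzyloxy)-3-[3-(benzyloxy)-2,4-dimethoxyphenyl]chroman-4-yl}-N-methoxy-N-methylacetamide
Conditions: MeNH(OMe)·HCl (3 equiv), iPrMgCl (6 equiv), THF, −20 → 0 °C
Reagents that add atoms: N,O-dimethylhydroxylamine hydrochloride CNOC.Cl
Why: Aminolysis of the methyl ester by the chloromagnesium amide of N,O-dimethylhydroxylamine (Weinreb amide synthesis) should proceed without touching C3 or C4, neither of which is α to the carbonyl group.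

Step 8
Reactants: 10 4-(benzyloxy)-2-hydroxybenzaldehyde; 11 methyl vinyl ketone (but-3-en-2-one)
Product: 12 1-[7-(benzyloxy)-2H-chromen-3-yl]ethan-1-one
Conditions: K2CO3 (0.5 equiv), butan-2-one, reflux
Reagents that add atoms: none
Why: Oxa-Michael addition of the phenoxide to the enone followed by intramolecular aldol condensation is the standard annulation of salicylaldehydes with vinyl ketones to 3-acyl-2H-chromenes.

Step 9
Reactants: 12 1-[7-(benzyloxy)-2H-chromen-3-yl]ethan-1-one
Product: 13 1-[(3S)-7-(benzyloxy)chroman-3-yl]ethan-1-one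
Conditions: [Ir(cod)(tBu-PHOX)]BArF (1 mol %, the enantiomer that furnishes the (3S) product), H2 (30 bar), CH2Cl2, 25 °C
Reagents that add atoms: none
Why: Iridium–phosphinooxazoline-catalysed asymmetric hydrogenation of the C=C bond of an α-substituted β-aryl enone should set C3'' by catalyst-controlled facial delivery of H2, while the ketone and the benzyl ether are inert to this homogeneous catalyst.

Step 10
Reactants: 13 1-[(3S)-7-(benzyloxy)chroman-3-yl]ethan-1-one
Product: 14 N'-{(1E)-1-[(3R)-7-(benzyloxy)chroman-3-yl]ethylidene}-2,4,6-triisopropylbenzenesulfonohydrazide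
Conditions: 2,4,6-iPr3C6H2SO2NHNH2 (1.05 equiv), THF, 25 °C, no acid
Reagents that add atoms: 2,4,6-triisopropylbenzenesulfonohydrazide NNS(=O)(=O)c1c(C(C)C)cc(C(C)C)cc1C(C)C
Why: Condensation of the methyl ketone with the arenesulfonyl hydrazide gives the (E)-hydrazone without added acid, conditions chosen so that C3'' is not epimerised through the ene-hydrazine tautomer.

Step 11
Reactants: 14 N'-{(1E)-1-[(3R)-7-(benzyloxy)chroman-3-yl]ethylidene}-2,4,6-triisopropylbenzenesulfonohydrazide; 9 2-{(3R,4S)-7-(benzyloxy)-3-[3-(benzyloxy)-2,4-dimethoxyphenyl]chroman-4-yl}-N-methoxy-N-methylacetamide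
Product: 16 1-{(3R,4S)-7-(benzyloxy)-3-[3-(benzyloxy)-2,4-dimethoxyphenyl]chroman-4-yl}-3-[(3R)-7-(benzyloxy)chroman-3-yl]but-3-en-2-one, via vinyllithium 15 (not isolated)
Conditions: 14 (1.4 equiv), n-BuLi (2.05 equiv per 14), THF, −78 → 0 °C; then 9, −78 °C; quench into cold 1 M HCl
Reagents that add atoms: none
Why: Shapiro reaction (deprotonation of the methyl group syn to the sulfonamide, then loss of sulfinate and N2) should give the 1-substituted vinyllithium 15 regioselectively, and its addition to the Weinreb amide stops at the chelated tetrahedral intermediate (Weinreb ketone synthesis), the acidic quench protonating the released amine before it can add to the new enone.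

Step 12
Reactants: 16 1-{(3R,4S)-7-(benzyloxy)-3-[3-(benzyloxy)-2,4-dimethoxyphenyl]chroman-4-yl}-3-[(3R)-7-(benzyloxy)chroman-3-yl]but-3-en-2-one
Product: 18 1-diazo-1-{(3R,4S)-7-(benzyloxy)-3-[3-(benzyloxy)-2,4-dimethoxyphenyl]chroman-4-yl}-3-[(3R)-7-(benzyloxy)chroman-3-yl]but-3-en-2-one, via trifluoroacetyl diketone 17 (not isolated)
Conditions: LiN(SiMe3)2 (1.1 equiv), THF, −78 °C; CF3CO2CH2CF3 (1.2 equiv); aq. HCl; then MsN3 (1.5 equiv), Et3N (1.5 equiv), H2O (1 equiv), MeCN, 25 °C
Reagents that add atoms: methanesulfonyl azide CS(=O)(=O)N=[N+]=[N-]; 2,2,2-trifluoroethyl trifluoroacetate O=C(OCC(F)(F)F)C(F)(F)F (its trifluoroacetyl group stays only in 17)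
Why: Detrifluoroacetylative diazo transfer (kinetic enolate trifluoroacetylation, then Regitz-type transfer from the sulfonyl azide to the activated 1,3-diketone) is the established way to α'-diazo enones; only the C1 methylene of 16 is enolisable, so the diazo group can enter nowhere else and no stereocentre bears an acidic hydrogen.

Step 13
Reactants: 19 chloroacetaldehyde dimethyl acetal (2-chloro-1,1-dimethoxyethane)
Product: 21 methoxyacetylene, via sodium methoxyacetylide 20 (not isolated)
Conditions: NaNH2 (3 equiv), liquid NH3, −33 °C; then cold aq. NaCl; product distilled into ClCH2CH2Cl at −30 °C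
Reagents that add atoms: none
Why: Twofold sodamide-induced elimination (HCl, then MeOH) from the chloroacetal gives the sodium acetylide 20, which water protonates, the classical preparation of alkoxyacetylenes.

Step 14
Reactants: 18 1-diazo-1-{(3R,4S)-7-(benzyloxy)-3-[3-(benzyloxy)-2,4-dimethoxyphenyl]chroman-4-yl}-3-[(3R)-7-(benzyloxy)chroman-3-yl]but-3-en-2-one; 21 methoxyacetylene
Product: 26 4-{(3R,4S)-7-(benzyloxy)-3-[3-(benzyloxy)-2,4-dimethoxyphenyl]chroman-4-yl}-5-[(3R)-7-(benzyloxy)chroman-3-yl]-3-methoxyphenol, via vinylketene 22 (not isolated), via cyclobutenone 23 (not isolated), via dienylketene 24 (not isolated), via cyclohexadienone 25 (not isolated)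
Conditions: 21 (4 equiv), ClCH2CH2Cl (degassed), hν (λ ≥ 300 nm, Pyrex, sealed tube), 20 °C; then 80 °C in the dark; K2CO3, MeOH wash of the crude
Reagents that add atoms: none
Why: Irradiation of 18 releases N2 with 1,2-shift of the alkenyl group from the carbonyl carbon to the former diazo carbon (Wolff rearrangement, bond d1–d6), and the ketene C=C of the resulting vinylketene 22 takes up methoxyacetylene in a [2+2] cycloaddition (bonds d3–d4 and d1–d2) to give cyclobutenone 23. Heating opens 23 by 4π electrocyclic ring opening to dienylketene 24, ring D is then closed by 6π electrocyclisation (bond d4–d5) and dienone 25 tautomerises to the phenol. The closest known reaction type is the photochemical Danheiser benzannulation of α-diazo ketones with alkoxy- and siloxyalkynes, applied here to a ketene with two bulky substituents. No stereocentre is formed, and C3, C4 and C3'' lie outside the reacting π system in a neutral medium, so they should be untouched. The step needs regioselectivity in the [2+2], secured by the polarised ynol ether, whose unsubstituted nucleophilic carbon bonds to the electrophilic ketene carbon so that OMe ends next to d1 and OH para to it. It also needs the alkenyl shift to outrun a 1,2-hydride shift from C4–H, which the high migratory aptitude of an sp2 carbon in the photochemical Wolff reaction should favour.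

Step 15
Reactants: 26 4-{(3R,4S)-7-(benzyloxy)-3-[3-(benzyloxy)-2,4-dimethoxyphenyl]chroman-4-yl}-5-[(3R)-7-(benzyloxy)chroman-3-yl]-3-methoxyphenol
Product: 27 4-[(3R,4S)-7-hydroxy-3-(3-hydroxy-2,4-dimethoxyphenyl)chroman-4-yl]-5-[(3R)-7-hydroxychroman-3-yl]-3-methoxyphenol (CNP0305801.1)
Conditions: H2 (1 atm), 10% Pd/C, THF/MeOH, 25 °C
Reagents that add atoms: none
Why: Catalytic hydrogenolysis of the three aryl benzyl ethers should release the phenols, the chroman C–O bonds being alkyl aryl ethers and the benzylic stereocentres C4 and C3'' carrying only C–C and C–H bonds that palladium does not cleave.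

Compound list
1 | 2,6-dimethoxyphenol | COc1cccc(OC)c1O | starting material
2 | 2-(benzyloxy)-1,3-dimethoxybenzene | COc1cccc(OC)c1OCc1ccccc1 | intermediate
3 | 2-(benzyloxy)-4-bromo-1,3-dimethoxybenzene | COc1ccc(Br)c(OC)c1OCc1ccccc1 | intermediate
4 | 7-hydroxychroman-4-one | O=C1CCOc2cc(O)ccc12 | starting material
5 | 7-(benzyloxy)chroman-4-one | O=C1CCOc2cc(OCc3ccccc3)ccc12 | intermediate
6 | rac-7-(benzyloxy)-3-[3-(benzyloxy)-2,4-dimethoxyphenyl]chroman-4-one (C3 racemic) | COc1ccc(C2COc3cc(OCc4ccccc4)ccc3C2=O)c(OC)c1OCc1ccccc1 | intermediate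
7 | (3R,4R)-7-(benzyloxy)-3-[3-(benzyloxy)-2,4-dimethoxyphenyl]chroman-4-ol (3,4-cis) | COc1ccc([C@@H]2COc3cc(OCc4ccccc4)ccc3[C@@H]2O)c(OC)c1OCc1ccccc1 | intermediate
8 | methyl 2-{(3R,4S)-7-(benzyloxy)-3-[3-(benzyloxy)-2,4-dimethoxyphenyl]chroman-4-yl}acetate (3,4-trans) | COc1ccc([C@@H]2COc3cc(OCc4ccccc4)ccc3[C@H]2CC(=O)OC)c(OC)c1OCc1ccccc1 | intermediate
9 | 2-{(3R,4S)-7-(benzyloxy)-3-[3-(benzyloxy)-2,4-dimethoxyphenyl]chroman-4-yl}-N-methoxy-N-methylacetamide | COc1ccc([C@@H]2COc3cc(OCc4ccccc4)ccc3[C@H]2CC(=O)N(C)OC)c(OC)c1OCc1ccccc1 | intermediate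
10 | 4-(benzyloxy)-2-hydroxybenzaldehyde | O=Cc1ccc(OCc2ccccc2)cc1O | starting material
11 | methyl vinyl ketone (but-3-en-2-one) | CC(=O)C=C | starting material
12 | 1-[7-(benzyloxy)-2H-chromen-3-yl]ethan-1-one | CC(=O)C1=Cc2ccc(OCc3ccccc3)cc2OC1 | intermediate
13 | 1-[(3S)-7-(benzyloxy)chroman-3-yl]ethan-1-one | CC(=O)[C@@H]1COc2cc(OCc3ccccc3)ccc2C1 | intermediate
14 | N'-{(1E)-1-[(3R)-7-(benzyloxy)chroman-3-yl]ethylidene}-2,4,6-triisopropylbenzenesulfonohydrazide | C/C(=N\NS(=O)(=O)c1c(C(C)C)cc(C(C)C)cc1C(C)C)[C@@H]1COc2cc(OCc3ccccc3)ccc2C1 | intermediate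
15 | {1-[(3R)-7-(benzyloxy)chroman-3-yl]vinyl}lithium | [Li]C(=C)[C@@H]1COc2cc(OCc3ccccc3)ccc2C1 | intermediate
16 | 1-{(3R,4S)-7-(benzyloxy)-3-[3-(benzyloxy)-2,4-dimethoxyphenyl]chroman-4-yl}-3-[(3R)-7-(benzyloxy)chroman-3-yl]but-3-en-2-one | COc1ccc([C@@H]2COc3cc(OCc4ccccc4)ccc3[C@H]2CC(=O)C(=C)[C@@H]2COc3cc(OCc4ccccc4)ccc3C2)c(OC)c1OCc1ccccc1 | intermediate
17 | 1,1,1-trifluoro-3-(unit A)-5-(unit B)hex-5-ene-2,4-dione (C3 of the chain unassigned, largely enolised; ring centres as in 16) | COc1ccc([C@@H]2COc3cc(OCc4ccccc4)ccc3[C@H]2C(C(=O)C(F)(F)F)C(=O)C(=C)[C@@H]2COc3cc(OCc4ccccc4)ccc3C2)c(OC)c1OCc1ccccc1 | intermediate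
18 | 1-diazo-1-{(3R,4S)-7-(benzyloxy)-3-[3-(benzyloxy)-2,4-dimethoxyphenyl]chroman-4-yl}-3-[(3R)-7-(benzyloxy)chroman-3-yl]but-3-en-2-one | COc1ccc([C@@H]2COc3cc(OCc4ccccc4)ccc3[C@H]2C(=[N+]=[N-])C(=O)C(=C)[C@@H]2COc3cc(OCc4ccccc4)ccc3C2)c(OC)c1OCc1ccccc1 | intermediate
19 | chloroacetaldehyde dimethyl acetal (2-chloro-1,1-dimethoxyethane) | COC(CCl)OC | starting material
20 | sodium methoxyacetylide | COC#[C-].[Na+] | intermediate
21 | methoxyacetylene (methoxyethyne) | COC#C | intermediate
22 | 2-(unit A)-3-(unit B)buta-1,3-dien-1-one, the vinylketene (ring centres as in 18) | COc1ccc([C@@H]2COc3cc(OCc4ccccc4)ccc3[C@H]2C(=C=O)C(=C)[C@@H]2COc3cc(OCc4ccccc4)ccc3C2)c(OC)c1OCc1ccccc1 | intermediate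
23 | 3-methoxy-4-(unit A)-4-[1-(unit B)vinyl]cyclobut-2-en-1-one (ring centres as in 18; quaternary C4 of the cyclobutenone unassigned) | COc1ccc([C@@H]2COc3cc(OCc4ccccc4)ccc3[C@H]2C2(C(=C)[C@@H]3COc4cc(OCc5ccccc5)ccc4C3)C(=O)C=C2OC)c(OC)c1OCc1ccccc1 | intermediate
24 | (3E)-3-methoxy-4-(unit A)-5-(unit B)hexa-1,3,5-trien-1-one, the dienylketene with ketenyl and vinyl groups cis (ring centres as in 18) | COc1ccc([C@@H]2COc3cc(OCc4ccccc4)ccc3[C@H]2/C(=C(/C=C=O)OC)C(=C)[C@@H]2COc3cc(OCc4ccccc4)ccc3C2)c(OC)c1OCc1ccccc1 | intermediate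
25 | 3-methoxy-4-(unit A)-5-(unit B)cyclohexa-2,4-dien-1-one (ring centres as in 18) | COc1ccc([C@@H]2COc3cc(OCc4ccccc4)ccc3[C@H]2C2=C([C@@H]3COc4cc(OCc5ccccc5)ccc4C3)CC(=O)C=C2OC)c(OC)c1OCc1ccccc1 | intermediate
26 | 4-{(3R,4S)-7-(benzyloxy)-3-[3-(benzyloxy)-2,4-dimethoxyphenyl]chroman-4-yl}-5-[(3R)-7-(benzyloxy)chroman-3-yl]-3-methoxyphenol | COc1ccc([C@@H]2COc3cc(OCc4ccccc4)ccc3[C@H]2c2c(OC)cc(O)cc2[C@@H]2COc3cc(OCc4ccccc4)ccc3C2)c(OC)c1OCc1ccccc1 | intermediate
27 | 4-[(3R,4S)-7-hydroxy-3-(3-hydroxy-2,4-dimethoxyphenyl)chroman-4-yl]-5-[(3R)-7-hydroxychroman-3-yl]-3-methoxyphenol (CNP0305801.1) | COc1ccc([C@@H]2COc3cc(O)ccc3[C@H]2c2c(OC)cc(O)cc2[C@@H]2COc3cc(O)ccc3C2)c(OC)c1O | target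

Total step count: 15.
Longest linear sequence: 10 steps (steps 1, 2, 4, 5, 6, 7, 11, 12, 14, 15).

Steps most likely to fail

First, step 14. After loss of N2, a 1,2-hydride shift from C4–H to the carbene carbon may outrun the alkenyl shift. The crowded ketene may also be captured by the alkyne too slowly under irradiation and be lost to dimerisation or to acylation of the product phenol. The fallback makes the same vinylketene in the dark by dehydrochlorination of an acid chloride and sets out from 8 and 13. The lithium enolate of 8 (LiN(iPr)2, THF, −78 °C) adds to ketone 13 to give the β-hydroxy ester F1. Dehydration with the Burgess reagent (toluene, 50 °C) gives the β,γ-unsaturated ester F2; any conjugated isomer converges later. Saponification (LiOH, THF/MeOH/H2O, 50 °C) gives the carboxylic acid F3, and (COCl)2 with catalytic DMF gives the acid chloride F4. Slow addition of Et3N to F4 and 21 in toluene (0 → 80 °C) should form 22 by elimination of HCl. The sequence then runs through 23, 24 and 25 and comes back to the route at 26.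

Second, step 11. Proton transfer from the α-methylene of 9 to the basic vinyllithium may return both fragments, fragmentation of the hydrazone dianion may be incomplete, and C3'' may lose configurational integrity while the hydrazone is made and metalated. The fallback is a Nozaki–Hiyama–Kishi coupling under neutral conditions and sets out from 13 and 9. Kinetic enolisation of 13 at the methyl group (KN(SiMe3)2, THF, −78 °C) and trapping with PhNTf2 gives the enol triflate F5. Reduction of 9 with iBu2AlH (THF, −78 °C) gives the aldehyde F6. CrCl2 with catalytic NiCl2 in DMF couples F5 and F6 to the allylic alcohol F7, whose carbinol epimers are of no consequence. Oxidation of F7 with Dess–Martin periodinane comes back to the route at 16.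

Third, step 9. Facial discrimination may be insufficient on an enone of this exact type, or the α-stereocentre may erode under the acidic iridium hydride. The fallback moves the stereo-defining hydrogenation to a carboxylic acid and sets out from 10. Annulation with acrolein (K2CO3, 1,4-dioxane, reflux) gives the chromene aldehyde F8. Pinnick oxidation (NaClO2, NaH2PO4, 2-methylbut-2-ene, t-BuOH/H2O) gives the chromene acid F9. Carboxylate-directed hydrogenation with Ru(OAc)2[(R)-BINAP] (or its antipode, whichever gives the (3S)-acid), H2 and MeOH gives the chroman acid F10. Coupling with MeNH(OMe)·HCl and EDC gives the Weinreb amide F11, and MeMgBr (THF, 0 °C) comes back to the route at 13.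

Further compounds
F1 | step 14 | methyl 2-{7-(benzyloxy)-3-[3-(benzyloxy)-2,4-dimethoxyphenyl]chroman-4-yl}-3-[7-(benzyloxy)chroman-3-yl]-3-hydroxybutanoate (ring centres as in 8 and 13; chain centres as a mixture) | COc1ccc([C@@H]2COc3cc(OCc4ccccc4)ccc3[C@H]2C(C(=O)OC)C(C)(O)[C@@H]2COc3cc(OCc4ccccc4)ccc3C2)c(OC)c1OCc1ccccc1
F2 | step 14 | methyl 2-{7-(benzyloxy)-3-[3-(benzyloxy)-2,4-dimethoxyphenyl]chroman-4-yl}-3-[7-(benzyloxy)chroman-3-yl]but-3-enoate (ring centres as in 8 and 13; C2 of the chain as a mixture) | COc1ccc([C@@H]2COc3cc(OCc4ccccc4)ccc3[C@H]2C(C(=O)OC)C(=C)[C@@H]2COc3cc(OCc4ccccc4)ccc3C2)c(OC)c1OCc1ccccc1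
F3 | step 14 | 2-{7-(benzyloxy)-3-[3-(benzyloxy)-2,4-dimethoxyphenyl]chroman-4-yl}-3-[7-(benzyloxy)chroman-3-yl]but-3-enoic acid (ring centres as in 8 and 13) | COc1ccc([C@@H]2COc3cc(OCc4ccccc4)ccc3[C@H]2C(C(=O)O)C(=C)[C@@H]2COc3cc(OCc4ccccc4)ccc3C2)c(OC)c1OCc1ccccc1
F4 | step 14 | 2-{7-(benzyloxy)-3-[3-(benzyloxy)-2,4-dimethoxyphenyl]chroman-4-yl}-3-[7-(benzyloxy)chroman-3-yl]but-3-enoyl chloride (ring centres as in 8 and 13) | COc1ccc([C@@H]2COc3cc(OCc4ccccc4)ccc3[C@H]2C(C(=O)Cl)C(=C)[C@@H]2COc3cc(OCc4ccccc4)ccc3C2)c(OC)c1OCc1ccccc1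
F5 | step 11 | 1-[(3S)-7-(benzyloxy)chroman-3-yl]vinyl trifluoromethanesulfonate | C=C(OS(=O)(=O)C(F)(F)F)[C@@H]1COc2cc(OCc3ccccc3)ccc2C1
F6 | step 11 | 2-{(3R,4S)-7-(benzyloxy)-3-[3-(benzyloxy)-2,4-dimethoxyphenyl]chroman-4-yl}acetaldehyde | COc1ccc([C@@H]2COc3cc(OCc4ccccc4)ccc3[C@H]2CC=O)c(OC)c1OCc1ccccc1
F7 | step 11 | 1-{(3R,4S)-7-(benzyloxy)-3-[3-(benzyloxy)-2,4-dimethoxyphenyl]chroman-4-yl}-3-[(3R)-7-(benzyloxy)chroman-3-yl]but-3-en-2-ol (carbinol centre as a mixture) | COc1ccc([C@@H]2COc3cc(OCc4ccccc4)ccc3[C@H]2CC(O)C(=C)[C@@H]2COc3cc(OCc4ccccc4)ccc3C2)c(OC)c1OCc1ccccc1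
F8 | step 9 | 7-(benzyloxy)-2H-chromene-3-carbaldehyde | O=CC1=Cc2ccc(OCc3ccccc3)cc2OC1
F9 | step 9 | 7-(benzyloxy)-2H-chromene-3-carboxylic acid | OC(=O)C1=Cc2ccc(OCc3ccccc3)cc2OC1
F10 | step 9 | (3S)-7-(benzyloxy)chroman-3-carboxylic acid | OC(=O)[C@@H]1COc2cc(OCc3ccccc3)ccc2C1
F11 | step 9 | (3S)-7-(benzyloxy)-N-methoxy-N-methylchroman-3-carboxamide | CON(C)C(=O)[C@@H]1COc2cc(OCc3ccccc3)ccc2C1
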